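**Retrosynthetic overview**

1. Feature: C8 to C8' of the target is a twenty-carbon all-E heptaene with methyls on C9, C13, C13' and C9', which is the carbon chain of crocetin dialdehyde. It is bounded by the C7=C8 alkene on ring A (the cyclohex-1-ene, C1–C6, 3R) and the C7'=C8' alkene on ring B (the cyclohex-2-ene, C1'–C6', 3'R,6'R).
2. Last disconnection: the two ester C–O bonds at C3 and C3', made by one double myristoylation of lutein after desilylation.
3. Key disconnection: C7'=C8' and then C7=C8, made in one flask by two Julia–Kocienski olefinations of the C20 dialdehyde with the ring B and ring A C10 1-phenyltetrazol-5-yl sulfones.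
4. Ring A is not built; it comes from (4R,6R)-actinol, with C7 added by enol triflate carbonylation. Ring B is made by mesityl oxide/ethyl acetoacetate annulation, with C3' set by CBS reduction and C6' selected by separation of the resulting epimers.
5. Order of ring formation: ring B only (step 7); no ring closes in or after the key step.

Key step: step 13

Assumption: crocetin dialdehyde and (4R,6R)-actinol are taken as purchasable; carotenoid numbering (ring A C1–C6, ring B C1'–C6') is used for the late intermediates, and all polyene work is done under argon with exclusion of light unless stated.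

**Ring A sulfone**

Step 1
Reactants: 1 (4R,6R)-4-hydroxy-2,2,6-trimethylcyclohexanone (actinol)
Product: 2 (4R,6R)-4-[(tert-butyldimethylsilyl)oxy]-2,2,6-trimethylcyclohexanone
Conditions: TBSCl, imidazole, DMF, rt
Reagents that add atoms: tert-butyldimethylsilyl chloride (TBSCl), CC(C)(C)[Si](C)(C)Cl
Why: Imidazole-promoted O-silylation of an unhindered secondary alcohol should proceed cleanly; the C4 carbinol centre (later C3) is untouched and the C6 centre is removed in step 2.

Step 2
Reactants: 2 (4R,6R)-4-[(tert-butyldimethylsilyl)oxy]-2,2,6-trimethylcyclohexanone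
Product: 3 (4R)-4-[(tert-butyldimethylsilyl)oxy]-2,6,6-trimethylcyclohex-1-en-1-yl trifluoromethanesulfonate
Conditions: LiN(iPr)2, THF, −78 → 0 °C; PhNTf2, −78 °C → rt; aq NH4Cl
Reagents that add atoms: N-phenylbis(trifluoromethanesulfonimide) (PhNTf2), O=S(=O)(N(c1ccccc1)S(=O)(=O)C(F)(F)F)C(F)(F)F
Why: Enol triflate formation; C2 is quaternary, so deprotonation can occur only at C6 and a single tetrasubstituted enolate is trapped on oxygen, leaving the silyloxy centre unchanged.

Step 3
Reactants: 3 (4R)-4-[(tert-butyldimethylsilyl)oxy]-2,6,6-trimethylcyclohex-1-en-1-yl trifluoromethanesulfonate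
Product: 4 methyl (4R)-4-[(tert-butyldimethylsilyl)oxy]-2,6,6-trimethylcyclohex-1-ene-1-carboxylate
Conditions: Pd(OAc)2 (5 mol%), PPh3, CO (1 atm), MeOH, Et3N, DMF, 60 °C
Reagents that add atoms: carbon monoxide, [C-]#[O+]; methanol, CO
Why: Palladium-catalysed alkoxycarbonylation of an enol triflate (oxidative addition of zerovalent palladium into the C–OTf bond, CO insertion, methanolysis of the acylpalladium) installs the future C7 on C6 of ring A.

Step 4
Reactants: 4 methyl (4R)-4-[(tert-butyldimethylsilyl)oxy]-2,6,6-trimethylcyclohex-1-ene-1-carboxylate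
Product: 5 [(4R)-4-[(tert-butyldimethylsilyl)oxy]-2,6,6-trimethylcyclohex-1-en-1-yl]methanol
Conditions: iBu2AlH (2.5 equiv), CH2Cl2, −78 → 0 °C; aq KNaC4H4O6
Reagents that add atoms: none
Why: 1,2-Reduction of the conjugated ester by the aluminium hydride should give the allylic alcohol without touching the silyl ether or the tetrasubstituted alkene.

Step 5
Reactants: 5 [(4R)-4-[(tert-butyldimethylsilyl)oxy]-2,6,6-trimethylcyclohex-1-en-1-yl]methanol
Product: 6 5-({[(4R)-4-[(tert-butyldimethylsilyl)oxy]-2,6,6-trimethylcyclohex-1-en-1-yl]methyl}sulfanyl)-1-phenyl-1H-tetrazole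
Conditions: 1-phenyl-1H-tetrazole-5-thiol, PPh3, DIAD, THF, 0 °C → rt
Reagents that add atoms: 1-phenyl-1H-tetrazole-5-thiol, Sc1nnnn1-c1ccccc1
Why: Mitsunobu thioetherification; the acidic thiol displaces the alkoxyphosphonium group at the primary carbon, and allylic transposition is blocked because the other allylic terminus (C5) is fully substituted.

Step 6
Reactants: 6 ring A sulfide
Product: 7 5-({[(4R)-4-[(tert-butyldimethylsilyl)oxy]-2,6,6-trimethylcyclohex-1-en-1-yl]methyl}sulfonyl)-1-phenyl-1H-tetrazole (ring A sulfone)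
Conditions: (NH4)6Mo7O24·4H2O (10 mol%), 30% H2O2, EtOH, 0 °C → rt
Reagents that add atoms: hydrogen peroxide, OO
Why: Peroxomolybdate-catalysed oxidation of sulfide to sulfone is selective for sulfur over the hindered ring alkene and leaves the silyl ether intact.

**Ring B sulfone**

Step 7
Reactants: 8 ethyl acetoacetate; 9 mesityl oxide
Product: 10 ethyl (±)-2,6,6-trimethyl-4-oxocyclohex-2-ene-1-carboxylate (racemic)
Conditions: ZnCl2, heptane–toluene, reflux, Dean–Stark
Reagents that add atoms: none
Why: Lewis-acid-promoted Michael addition of the acetoacetate methylene to the β-carbon of mesityl oxide, followed by intramolecular aldol condensation of the distal methyl ketone onto the acetoacetate carbonyl (Robinson-type annulation), closes ring B with the 2,6,6-trimethyl pattern, the C4 oxygen and the C1 ester in place; C1 forms racemic and is sorted in step 8.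

Step 8
Reactants: 10 ethyl (±)-2,6,6-trimethyl-4-oxocyclohex-2-ene-1-carboxylate
Product: 11 ethyl (1R,4R)-4-hydroxy-2,6,6-trimethylcyclohex-2-ene-1-carboxylate (trans)
Conditions: (S)-1-methyl-3,3-diphenyltetrahydro-1H,3H-pyrrolo[1,2-c][1,3,2]oxazaborole (20 mol%), catecholborane, toluene, −78 °C; silica chromatography of the C1 epimers
Reagents that add atoms: none
Why: CBS reduction; the (S)-oxazaborolidine binds the carbonyl anti to the alkenyl flank and delivers hydride to the face that gives the 4R carbinol whatever the C1 configuration, so (1R)-10 should give trans-(1R,4R)-11 and (1S)-10 the cis-(1S,4R) epimer, which are diastereomers separable on silica; C4 (later C3') is set by the catalyst and C1 (later C6') is selected by the separation, using at most half of 10.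

Step 9
Reactants: 11 ethyl (1R,4R)-4-hydroxy-2,6,6-trimethylcyclohex-2-ene-1-carboxylate
Product: 12 ethyl (1R,4R)-4-[(tert-butyldimethylsilyl)oxy]-2,6,6-trimethylcyclohex-2-ene-1-carboxylate
Conditions: TBSCl, imidazole, DMF, rt
Reagents that add atoms: tert-butyldimethylsilyl chloride (TBSCl), CC(C)(C)[Si](C)(C)Cl
Why: O-Silylation of the allylic secondary alcohol under weakly basic conditions should not epimerise the ester-bearing C1 or ionise the allylic C–O bond.

Step 10
Reactants: 12 ethyl (1R,4R)-4-[(tert-butyldimethylsilyl)oxy]-2,6,6-trimethylcyclohex-2-ene-1-carboxylate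
Product: 13 [(1R,4R)-4-[(tert-butyldimethylsilyl)oxy]-2,6,6-trimethylcyclohex-2-en-1-yl]methanol
Conditions: iBu2AlH (3 equiv), CH2Cl2, −78 → 0 °C; aq KNaC4H4O6
Reagents that add atoms: none
Why: Hydride reduction of the ester to the primary alcohol with a non-basic aluminium hydride avoids enolisation at C1, which stops being epimerisable once the carbonyl is gone.

Step 11
Reactants: 13 [(1R,4R)-4-[(tert-butyldimethylsilyl)oxy]-2,6,6-trimethylcyclohex-2-en-1-yl]methanol
Product: 14 5-({[(1R,4R)-4-[(tert-butyldimethylsilyl)oxy]-2,6,6-trimethylcyclohex-2-en-1-yl]methyl}sulfanyl)-1-phenyl-1H-tetrazole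
Conditions: 1-phenyl-1H-tetrazole-5-thiol, PPh3, DIAD, THF, 0 → 40 °C
Reagents that add atoms: 1-phenyl-1H-tetrazole-5-thiol, Sc1nnnn1-c1ccccc1
Why: Mitsunobu thioetherification at the primary carbon; the substitution is at CH2 and not at a stereocentre, so C1 and C4 keep their configurations.

Step 12
Reactants: 14 ring B sulfide
Product: 15 5-({[(1R,4R)-4-[(tert-butyldimethylsilyl)oxy]-2,6,6-trimethylcyclohex-2-en-1-yl]methyl}sulfonyl)-1-phenyl-1H-tetrazole (ring B sulfone)
Conditions: (NH4)6Mo7O24·4H2O (10 mol%), 30% H2O2, EtOH, 0 °C → rt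
Reagents that add atoms: hydrogen peroxide, OO
Why: Peroxomolybdate-catalysed oxidation of sulfide to sulfone should spare the trisubstituted ring alkene and the allylic silyl ether.

**Assembly and end game**

Step 13
Reactants: 15 ring B sulfone; 16 crocetin dialdehyde, (2E,4E,6E,8E,10E,12E,14E)-2,6,11,15-tetramethylhexadeca-2,4,6,8,10,12,14-heptaenedial; 7 ring A sulfone
Product: 18 lutein bis(tert-butyldimethylsilyl) ether (all-E; 3R,3'R,6'R), via C30 apo-aldehyde 17 (not isolated)
Conditions: 15 + KN(SiMe3)2 (0.98 equiv), THF, −78 °C, added slowly to 16 (1.1 equiv), THF, −78 → −20 °C, argon purge; then 7 (1.6 equiv) premetalated with KN(SiMe3)2 (1.55 equiv) in THF at −78 °C, added, −78 °C → rt; aq NH4Cl; dark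
Reagents that add atoms: none
Why: Julia–Kocienski olefination run twice in one flask: each potassium α-sulfonyl carbanion adds to a formyl terminus, the β-alkoxide attacks C5 of the phenyltetrazole (Smiles rearrangement), and the resulting sulfinate expels SO2 and potassium 1-phenyltetrazol-5-olate to leave first the C7'=C8' and then the C7=C8 double bond. The closest known reaction type is the Julia–Kocienski olefination of polyene aldehydes and dialdehydes with heteroaryl sulfones in C10 + C20 + C10 carotenoid assembly. No ring is closed and no stereocentre is created; C3, C3' and C6' arrive with 7 and 15, and the non-conjugated C7' carbanion together with substoichiometric KN(SiMe3)2 leaves the C6'–H and the C4'=C5' alkene of ring B untouched. Mono- before bis-olefination is secured by adding the carbanion of 15 slowly to an excess of 16, whose second formyl group activates the first through the heptaene, so that 16 is more electrophilic than the apo-aldehyde 17. E geometry at C7'=C8' is favoured by the potassium counterion in THF (open transition state, anti adduct) with the unstabilised, β-branched sulfone 15. The allylic sulfone 7 may deliver part of the C7=C8 bond as Z, which is corrected by the equilibration in step 14.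

Step 14
Reactants: 18 lutein bis(tert-butyldimethylsilyl) ether (crude, carried together with its 7Z and 7'Z isomers)
Product: 19 lutein, (3R,3'R,6'R)-β,ε-carotene-3,3'-diol (all-E)
Conditions: I2 (2 mol%), CH2Cl2–hexane, diffuse daylight, rt; aq Na2S2O3 wash; then Bu4NF, THF, 0 °C → rt; crystallisation from CH2Cl2–hexane
Reagents that add atoms: none
Why: Iodine atoms add reversibly to the polyene so that the alkene geometries equilibrate under thermodynamic control toward all-E (the hindered 7Z and 7'Z forms are depleted), after which fluoride cleaves both Si–O bonds (silyl ether deprotection) without acid that could ionise the allylic C3' oxygen, and all-E lutein is expected to crystallise away from the minor unhindered Z isomers; no stereocentre is affected.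

Step 15
Reactants: 19 lutein
Product: 20 lutein dimyristate, (3R,3'R,6'R)-β,ε-carotene-3,3'-diyl ditetradecanoate
Conditions: tetradecanoyl chloride (3 equiv), pyridine, 4-(dimethylamino)pyridine (cat.), CH2Cl2, 0 °C → rt, dark
Reagents that add atoms: tetradecanoyl chloride (myristoyl chloride), CCCCCCCCCCCCCC(=O)Cl
Why: Base-mediated O-acylation (nucleophilic acyl substitution) of both secondary hydroxyl groups in one operation; pyridine takes up HCl so the allylic C3'–O bond is not ionised, and since no C–O bond at C3 or C3' is broken both configurations are retained.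

**Compound list**

1 | (4R,6R)-4-hydroxy-2,2,6-trimethylcyclohexanone (actinol) | O[C@@H]1C[C@@H](C)C(=O)C(C)(C)C1 | starting material
2 | (4R,6R)-4-[(tert-butyldimethylsilyl)oxy]-2,2,6-trimethylcyclohexanone | CC(C)(C)[Si](C)(C)O[C@@H]1C[C@@H](C)C(=O)C(C)(C)C1 | intermediate
3 | (4R)-4-[(tert-butyldimethylsilyl)oxy]-2,6,6-trimethylcyclohex-1-en-1-yl trifluoromethanesulfonate | CC(C)(C)[Si](C)(C)O[C@@H]1CC(C)=C(OS(=O)(=O)C(F)(F)F)C(C)(C)C1 | intermediate
4 | methyl (4R)-4-[(tert-butyldimethylsilyl)oxy]-2,6,6-trimethylcyclohex-1-ene-1-carboxylate | CC(C)(C)[Si](C)(C)O[C@@H]1CC(C)=C(C(=O)OC)C(C)(C)C1 | intermediate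
5 | [(4R)-4-[(tert-butyldimethylsilyl)oxy]-2,6,6-trimethylcyclohex-1-en-1-yl]methanol | CC(C)(C)[Si](C)(C)O[C@@H]1CC(C)=C(CO)C(C)(C)C1 | intermediate
6 | ring A sulfide, 5-({[(4R)-4-[(tert-butyldimethylsilyl)oxy]-2,6,6-trimethylcyclohex-1-en-1-yl]methyl}sulfanyl)-1-phenyl-1H-tetrazole | CC(C)(C)[Si](C)(C)O[C@@H]1CC(C)=C(CSc2nnnn2-c2ccccc2)C(C)(C)C1 | intermediate
7 | ring A sulfone, 5-({[(4R)-4-[(tert-butyldimethylsilyl)oxy]-2,6,6-trimethylcyclohex-1-en-1-yl]methyl}sulfonyl)-1-phenyl-1H-tetrazole | CC(C)(C)[Si](C)(C)O[C@@H]1CC(C)=C(CS(=O)(=O)c2nnnn2-c2ccccc2)C(C)(C)C1 | intermediate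
8 | ethyl acetoacetate | CCOC(=O)CC(C)=O | starting material
9 | mesityl oxide | CC(C)=CC(C)=O | starting material
10 | ethyl (±)-2,6,6-trimethyl-4-oxocyclohex-2-ene-1-carboxylate (racemic) | CCOC(=O)C1C(C)=CC(=O)CC1(C)C | intermediate
11 | ethyl (1R,4R)-4-hydroxy-2,6,6-trimethylcyclohex-2-ene-1-carboxylate (trans) | CCOC(=O)[C@H]1C(C)=C[C@H](O)CC1(C)C | intermediate
12 | ethyl (1R,4R)-4-[(tert-butyldimethylsilyl)oxy]-2,6,6-trimethylcyclohex-2-ene-1-carboxylate | CCOC(=O)[C@H]1C(C)=C[C@H](O[Si](C)(C)C(C)(C)C)CC1(C)C | intermediate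
13 | [(1R,4R)-4-[(tert-butyldimethylsilyl)oxy]-2,6,6-trimethylcyclohex-2-en-1-yl]methanol | OC[C@H]1C(C)=C[C@H](O[Si](C)(C)C(C)(C)C)CC1(C)C | intermediate
14 | ring B sulfide, 5-({[(1R,4R)-4-[(tert-butyldimethylsilyl)oxy]-2,6,6-trimethylcyclohex-2-en-1-yl]methyl}sulfanyl)-1-phenyl-1H-tetrazole | S(C[C@H]1C(C)=C[C@H](O[Si](C)(C)C(C)(C)C)CC1(C)C)c1nnnn1-c1ccccc1 | intermediate
15 | ring B sulfone, 5-({[(1R,4R)-4-[(tert-butyldimethylsilyl)oxy]-2,6,6-trimethylcyclohex-2-en-1-yl]methyl}sulfonyl)-1-phenyl-1H-tetrazole | O=S(=O)(C[C@H]1C(C)=C[C@H](O[Si](C)(C)C(C)(C)C)CC1(C)C)c1nnnn1-c1ccccc1 | intermediate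
16 | crocetin dialdehyde (all-E C20 dial) | O=C/C(C)=C/C=C/C(C)=C/C=C/C=C(C)/C=C/C=C(C)/C=O | starting material
17 | C30 apo-aldehyde, (3R,6R)-3-[(tert-butyldimethylsilyl)oxy]-8'-apo-ε-caroten-8'-al (all-E) | O=C/C(C)=C/C=C/C(C)=C/C=C/C=C(C)/C=C/C=C(C)/C=C/[C@H]1C(C)=C[C@H](O[Si](C)(C)C(C)(C)C)CC1(C)C | intermediate (not isolated)
18 | lutein bis(tert-butyldimethylsilyl) ether, (3R,3'R,6'R)-3,3'-bis[(tert-butyldimethylsilyl)oxy]-β,ε-carotene (all-E) | CC(C)(C)[Si](C)(C)O[C@@H]1CC(C)=C(/C=C/C(C)=C/C=C/C(C)=C/C=C/C=C(C)/C=C/C=C(C)/C=C/[C@H]2C(C)=C[C@H](O[Si](C)(C)C(C)(C)C)CC2(C)C)C(C)(C)C1 | intermediate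
19 | lutein, (3R,3'R,6'R)-β,ε-carotene-3,3'-diol (all-E) | O[C@@H]1CC(C)=C(/C=C/C(C)=C/C=C/C(C)=C/C=C/C=C(C)/C=C/C=C(C)/C=C/[C@H]2C(C)=C[C@H](O)CC2(C)C)C(C)(C)C1 | intermediate
20 | lutein dimyristate | CCCCCCCCCCCCCC(=O)O[C@@H]1CC(C)=C(/C=C/C(C)=C/C=C/C(C)=C/C=C/C=C(C)/C=C/C=C(C)/C=C/[C@H]2C(C)=C[C@H](OC(=O)CCCCCCCCCCCCC)CC2(C)C)C(C)(C)C1 | target

**Step count**

Total: 15 steps. Longest linear sequence: 9 steps (steps 1–6 or steps 7–12, then steps 13–15).

**Steps most likely to fail**

Step 13. The dialdehyde and the apo-aldehyde may compete for the first carbanion, giving the symmetrical ε,ε- and β,β-carotenoids beside the wanted one. SO2 set free in the first stage and residual dialdehyde may also consume the second carbanion, and the allylic carbanion may add with little E preference. Fallback (sets out from 15, 16 and 5, returns at 18): the first olefination is run on its own with a threefold excess of 16, and the apo-aldehyde 17 is isolated by chromatography with recovery of surplus 16. Ring A is then attached as a phosphorus ylide instead of a sulfone carbanion. Alcohol 5 is converted with CBr4 and PPh3 (CH2Cl2, 0 °C) into the allylic bromide F1, which is quaternised with PPh3 in toluene to the phosphonium bromide F2. The ylide from F2 (NaN(SiMe3)2, THF, −78 °C) is condensed with isolated 17 in a Wittig reaction, which should give 18 as an E/Z mixture at C7=C8 for equilibration in step 14.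

Step 8. Catalyst control may be incomplete on one enantiomer of the racemic ketone, which would lower the enantiomeric purity of the trans alcohol, and the two epimers may be hard to separate. Fallback (sets out from 10, returns at 11): Luche reduction of 10 (NaBH4, CeCl3·7H2O, MeOH, −20 °C) should give the racemic cis and trans allylic alcohols, from which the racemic trans alcohol F3 is separated by chromatography. F3 is esterified with (S)-2-methoxy-2-phenylacetic acid (N,N'-dicyclohexylcarbodiimide, 4-(dimethylamino)pyridine, CH2Cl2, 0 °C), and the two diastereomeric esters are separated by chromatography or crystallisation. The (1R,4R) ester, the (S)-O-methylmandelate F4, is to be identified by the shielding pattern of its 1H NMR signals and cleaved with K2CO3 in EtOH to return 11.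

Step 11. Displacement at the primary carbon next to the ring methine flanked by the quaternary C6 may be slow, so that the activated alcohol decomposes or eliminates before the thiol attacks. Fallback (sets out from 13, returns at 14): alcohol 13 is converted with Tf2O and 2,6-lutidine (CH2Cl2, −78 °C) into the primary triflate F5. F5 is treated without storage with potassium 1-phenyl-1H-tetrazole-5-thiolate (from the thiol and K2CO3, DMF, 0 °C → rt), which should give 14 by direct displacement of the far better leaving group.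

**Further compounds**

F1 | step 13 | (4R)-1-(bromomethyl)-4-[(tert-butyldimethylsilyl)oxy]-2,6,6-trimethylcyclohex-1-ene | CC(C)(C)[Si](C)(C)O[C@@H]1CC(C)=C(CBr)C(C)(C)C1
F2 | step 13 | {[(4R)-4-[(tert-butyldimethylsilyl)oxy]-2,6,6-trimethylcyclohex-1-en-1-yl]methyl}triphenylphosphonium bromide | CC(C)(C)[Si](C)(C)O[C@@H]1CC(C)=C(C[P+](c2ccccc2)(c2ccccc2)c2ccccc2)C(C)(C)C1.[Br-]
F3 | step 8 | ethyl (±)-trans-4-hydroxy-2,6,6-trimethylcyclohex-2-ene-1-carboxylate (racemate, both enantiomers shown) | CCOC(=O)[C@H]1C(C)=C[C@H](O)CC1(C)C.CCOC(=O)[C@@H]1C(C)=C[C@@H](O)CC1(C)C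
F4 | step 8 | ethyl (1R,4R)-4-{[(2S)-2-methoxy-2-phenylacetyl]oxy}-2,6,6-trimethylcyclohex-2-ene-1-carboxylate | CCOC(=O)[C@H]1C(C)=C[C@H](OC(=O)[C@@H](OC)c2ccccc2)CC1(C)C
F5 | step 11 | [(1R,4R)-4-[(tert-butyldimethylsilyl)oxy]-2,6,6-trimethylcyclohex-2-en-1-yl]methyl trifluoromethanesulfonate | O=S(=O)(OC[C@H]1C(C)=C[C@H](O[Si](C)(C)C(C)(C)C)CC1(C)C)C(F)(F)F
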